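Step 2 has a larger constant than step 1, and X.J is made by the one and used by the other.

    X + J → X.J (k1 = 0.023 L mol⁻¹ s⁻¹)
    J + X.J → J.X.J (k2 = 0.039 L mol⁻¹ s⁻¹)
    J + J.X.J → G (k3 = 0.045 L mol⁻¹ s⁻¹)
    J + G → J.G (k4 = 0.0020 L mol⁻¹ s⁻¹)
    X.J ⇌ Z (K5 = 0.39, k5 = 0.0021 s⁻¹)

| setting | Wednesday's | Monday's | Friday's |
|---|---|---|---|
| X | 32 mM (in portions, 2) | 32 mM (in portions, 2) | 32 mM (in portions, 2) |
| J | 33.6 mM | 33.6 mM | 33.6 mM |
| time | 3.0 h | 3.0 h | 3.0 h |
| remark | the portions of X follow each other after 1.0 h, the first at the start | the portions of X follow each other after 1.5 h, the first at the start | the portions of X follow each other after 2.5 h, the first at the start |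

- amount of X.J at the end, in percent of the X charged for Wednesday's, Monday's, Friday's, in this order
- how the row runs (rises all the way / falls, then rises / hardly changes / falls all the way / rises, then falls)

- "hardly changes" means that all values lie within two and a half points (for a concentration: within two and a half percent of the largest)
- run time (Wednesday's): 3.0 h

Follow one molecule. After step 1 it swaps between X.J and Z. Forward and back together, that swap has a half-life of 0.0257 h, shorter than the 0.15 h of X.J by step 2 with J as charged. So, with the swap the quicker, the molecule spends a share 0.719 of its time as X.J, the form that J can hit.

Now take the fork. An X molecule meets J with constant k1, and a molecule in the X.J and Z pool meets it with k2 times that share. J stands in both rates, so their ratio, a selectivity factor of 1.22, holds whatever J is doing. The pool in a portion therefore depends on the share of X left in that portion: you can reckon that it peaks when that share is 0.405. At that point X.J is 23.9 % of the portion, the ceiling on X.J per portion, for these constants and while the swap keeps up.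

I bracket the flasks by two extremes, both of them reckonings. Let both portions enter together: my hand balance of J puts a batch close to its peak at about one equivalent, and 1.05 equivalents are charged, so I put X.J near 23.9 % of the X charged. Let the first portion instead take the whole of J before the second arrives: with 2.10 equivalents it passes its peak, and X.J lies below the one-portion ceiling of 11.9 % of the X charged. J is the limiting reagent, and a longer wait gives the first portion more of it and the second less. I expect a falling row under 23.9 %, with the longest wait closest to the second extreme.

The forecast gives 16.2 %, 12.9 % and 9.1 %, a row that falls all the way: “Late portions meet almost no J, so the row falls.” Its numbers are sharper than my bracket, and its last stands below 11.9 %.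

Wednesday's, Monday's and Friday's flasks gave 16.1 %, 13.0 % and 9.16 %, and the row falls all the way; Wednesday's stands under 23.9 %, Friday's under 11.9 %. In Wednesday's flask the half-life of X.J by step 2 went from 0.15 h with J as charged to 98 h at 3.00 h, longer than the run of 3.0 h, with 0.150 % of J's charge left. At 30.0 h Wednesday's X.J still stands at 16.2 %.

Its constants belong to no real substance; the rest is arithmetic.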